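**Plan**

- Retrosynthesis: the five O–CH3 bonds and the quinone oxidation level of ring B are removed last. Ring D is then cut at C3–C4 and O1–C2, which leads back to an aryl-substituted dioxinone and 1,1-dimethoxyethene.
- Enabling feature: in ring D (4-hydroxy-2-pyrone; O1, C2, C3, C4, C5, C6) the atoms C4, C5, C6 and O1 form an acylketene (O=C=CH–C(=O)–CH2Ar) and C2–C3 form a ketene acetal, so the ring can be made by a [4+2] union at carbon instead of by lactonisation.
- Further cuts: the ArCH2–dioxinone bond (Pd γ-arylation of a silyl dienol ether), the diaryl ketone C–C bond (aryllithium plus aldehyde, then oxidation), and the C1–C8a bond of ring A (iodocyclisation of an aryl ynone).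
- Forward order: ring A is closed onto the trimethoxybenzene that becomes ring B; the naphthalene is joined to ring C as the ketone; the dioxinone is attached; ring D is closed; ring B is oxidised to the quinone; all methyl ethers are cleaved.
- Stereochemistry: the target has no stereocentre. The one stereocentre on the way (a diaryl carbinol) is racemic and is removed by oxidation.

Key step: step 12

Remark: ring A is the benzenoid ring of the naphthoquinone (CH3, aroyl, OH), ring B the quinone ring, ring C the resorcinol ring and ring D the pyrone; quinone and pyrone are written in the tautomeric forms of the target SMILES.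

**Route**

Step 1
Reactants: 1 3-bromo-4,5-dimethoxybenzaldehyde
Product: 3 3-bromo-4,5-dimethoxyphenol, via aryl formate 2 (not isolated)
Conditions: mCPBA, CH2Cl2, 25 °C; aq NaHCO3 wash; K2CO3 (cat.), MeOH, 25 °C
Reagents that add atoms: 3-chloroperoxybenzoic acid, OOC(=O)c1cccc(Cl)c1
Why: Baeyer–Villiger oxidation, in which the electron-rich aryl group (para-methoxy) migrates in preference to hydride and the resulting formate is transesterified by methanol, leaving the aryl bromide untouched.

Step 2
Reactants: 3 3-bromo-4,5-dimethoxyphenol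
Product: 4 1-bromo-2,3,5-trimethoxybenzene
Conditions: MeI, K2CO3, acetone, 56 °C
Reagents that add atoms: iodomethane, CI
Why: Williamson O-methylation of the phenoxide, the only nucleophilic site, sets the 1,2,4-trioxygenation pattern of the later ring B with bromine at the position that electrophilic substitution of 1,2,4-trimethoxybenzene cannot reach.

Step 3
Reactants: 4 1-bromo-2,3,5-trimethoxybenzene; 5 2-bromo-1-(morpholin-4-yl)ethan-1-one
Product: 7 1-(morpholin-4-yl)-2-(2,3,5-trimethoxyphenyl)ethan-1-one, via zinc amide enolate 6 (not isolated)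
Conditions: 5, Zn dust, THF, 25 °C; then 4, Pd(dba)2 (3 mol %), P(tBu)3 (3 mol %), THF, 25 → 60 °C
Reagents that add atoms: none
Why: Negishi-type α-arylation of a Reformatsky zinc amide enolate under zerovalent palladium with P(tBu)3 tolerates electron-rich ortho-methoxy bromoarenes, and the weakly basic zinc enolate should stop cleanly at monoarylation.

Step 4
Reactants: 7 1-(morpholin-4-yl)-2-(2,3,5-trimethoxyphenyl)ethan-1-one; 8 prop-1-yn-1-ylmagnesium bromide (CH3C≡CMgBr, commercial THF solution)
Product: 10 1-(2,3,5-trimethoxyphenyl)pent-3-yn-2-one, via magnesium aminal alkoxide 9 (not isolated)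
Conditions: 8 (2.5 equiv), THF, 0 → 25 °C; then H2O
Reagents that add atoms: none
Why: acyl substitution of a morpholine amide by an alkynyl Grignard reagent, in which the tetrahedral adduct persists until aqueous work-up so that the ynone is released only then and no tertiary alcohol can form.

Step 5
Reactants: 10 1-(2,3,5-trimethoxyphenyl)pent-3-yn-2-one
Product: 11 3-iodo-5,7,8-trimethoxy-4-methylnaphthalen-2-ol
Conditions: I2 (1.2 equiv), NaHCO3, MeCN, 0 → 25 °C
Reagents that add atoms: iodine, II
Why: iodonium-induced 6-endo-dig carbocyclisation of a 1-aryl-3-alkyn-2-one, in which the only free ring carbon next to the side chain (para to one methoxy, ortho to another) attacks the activated alkyne and enolisation gives the 3-iodo-2-naphthol with iodine between the methyl- and hydroxyl-bearing carbons, while near-stoichiometric I2 limits further iodination of the naphthol.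

Step 6
Reactants: 11 3-iodo-5,7,8-trimethoxy-4-methylnaphthalen-2-ol
Product: 12 2-iodo-3,5,6,8-tetramethoxy-1-methylnaphthalene
Conditions: MeI, K2CO3, DMF, 25 °C
Reagents that add atoms: iodomethane, CI
Why: Williamson methylation masks the naphthol before organolithium chemistry, and the phenoxide next to iodine still alkylates readily in a dipolar aprotic solvent.

Step 7
Reactants: 13 1-bromo-3,5-dimethoxybenzene
Product: 15 2-bromo-4,6-dimethoxybenzaldehyde, via iminium chloride 14 (not isolated)
Conditions: POCl3, DMF, 0 → 90 °C; then ice-water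
Reagents that add atoms: N,N-dimethylformamide, CN(C)C=O (formyl carbon); water, O (carbonyl oxygen)
Why: Vilsmeier–Haack formylation of this arene should occur mainly para to one methoxy group and ortho to bromine, not between the two methoxy groups, and the minor isomeric aldehyde would be removed by crystallisation.

Step 8
Reactants: 12 2-iodo-3,5,6,8-tetramethoxy-1-methylnaphthalene; 15 2-bromo-4,6-dimethoxybenzaldehyde
Product: 17 (2-bromo-4,6-dimethoxyphenyl)(3,5,6,8-tetramethoxy-1-methylnaphthalen-2-yl)methanol (racemic), via naphthyllithium 16 (not isolated)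
Conditions: 12, n-BuLi (1.0 equiv), THF, −78 °C; then 15, −78 → −20 °C; H2O
Reagents that add atoms: none
Why: iodine–lithium exchange followed by 1,2-addition of the aryllithium to the aldehyde, which at −78 °C should be far faster than bromine–lithium exchange with the aryl bromide of 15; the new carbinol centre is formed racemic and is removed in step 9.

Step 9
Reactants: 17 (2-bromo-4,6-dimethoxyphenyl)(3,5,6,8-tetramethoxy-1-methylnaphthalen-2-yl)methanol
Product: 18 (2-bromo-4,6-dimethoxyphenyl)(3,5,6,8-tetramethoxy-1-methylnaphthalen-2-yl)methanone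
Conditions: Dess–Martin periodinane, CH2Cl2, 25 °C
Reagents that add atoms: none
Why: Dess–Martin oxidation converts the crowded secondary diaryl carbinol to the ketone under neutral conditions that spare the electron-rich rings and the aryl bromide.

Step 10
Reactants: 19 2,2,6-trimethyl-4H-1,3-dioxin-4-one
Product: 21 [(2,2-dimethyl-6-methylidene-6H-1,3-dioxin-4-yl)oxy]trimethylsilane, via lithium dienolate 20 (not isolated)
Conditions: LiN(iPr)2 (commercial solution), THF, −78 °C; Me3SiCl, −78 → 0 °C
Reagents that add atoms: chlorotrimethylsilane, C[Si](C)(C)Cl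
Why: kinetic deprotonation of the γ-methyl group gives the vinylogous enolate, which is silylated on oxygen to the silyl dienol ether.

Step 11
Reactants: 18 (2-bromo-4,6-dimethoxyphenyl)(3,5,6,8-tetramethoxy-1-methylnaphthalen-2-yl)methanone; 21 [(2,2-dimethyl-6-methylidene-6H-1,3-dioxin-4-yl)oxy]trimethylsilane
Product: 22 6-{[3,5-dimethoxy-2-(3,5,6,8-tetramethoxy-1-methylnaphthalene-2-carbonyl)phenyl]methyl}-2,2-dimethyl-4H-1,3-dioxin-4-one
Conditions: 21 (2 equiv), Pd2(dba)3 (2.5 mol %), P(tBu)3 (10 mol %), ZnF2 (0.6 equiv), DMF, 70 °C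
Reagents that add atoms: none
Why: palladium-catalysed γ-arylation of a silyl dienol ether, in which zerovalent palladium inserts into the C–Br bond activated by the ortho carbonyl, fluoride-assisted transmetalation delivers the dienolate and reductive elimination at the terminal carbon is favoured by the bulky phosphine and by retained conjugation, while the tetra-ortho-substituted ketone is too hindered for vinylogous aldol addition.

Step 12
Reactants: 22 6-{[3,5-dimethoxy-2-(3,5,6,8-tetramethoxy-1-methylnaphthalene-2-carbonyl)phenyl]methyl}-2,2-dimethyl-4H-1,3-dioxin-4-one; 23 1,1-dimethoxyethene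
Product: 26 2-{[3,5-dimethoxy-2-(3,5,6,8-tetramethoxy-1-methylnaphthalene-2-carbonyl)phenyl]methyl}-6-methoxy-4H-pyran-4-one, via acylketene 24 (not isolated), via dimethoxydihydropyranone 25 (not isolated)
Conditions: 23 (10 equiv), toluene, 110 °C (sealed vessel), 22 added over 2 h; evaporate; pyridinium p-toluenesulfonate (cat.), CH2Cl2, 25 °C
Reagents that add atoms: none
Why: On heating, 22 loses acetone by retro-[4+2] to give acylketene 24, whose O=C–CH=C=O unit is an electron-poor oxadiene. The nucleophilic CH2 carbon of 1,1-dimethoxyethene bonds to the ketene carbon (C3–C4) and the ketone oxygen closes on the dimethoxy-substituted carbon (O1–C2), concertedly or through a short-lived zwitterion, giving the cyclic ortho ester 25, which loses methanol to the 2-methoxy-4-pyranone 26. The closest known reaction type is the hetero-Diels–Alder capture of dioxinone-derived acylketenes by enol ethers and ketene acetals to give 4-pyranones. Ring D is closed as a six-membered ring by union of the four-atom C4–C5–C6–O1 unit with the two-carbon C2–C3 unit, one bond at carbon and one at oxygen in the same operation, and no stereocentre is formed. The step needs bimolecular capture of 24 ahead of its dimerisation and ahead of intramolecular C-acylation of ring C at the free position next to the CH2 group. A tenfold excess of the strongly nucleophilic acetal, slow generation of the ketene and the neutral medium, which leaves the acidic ArCH2 group and the hindered diaryl ketone alone, should secure this.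

Step 13
Reactants: 26 2-{[3,5-dimethoxy-2-(3,5,6,8-tetramethoxy-1-methylnaphthalene-2-carbonyl)phenyl]methyl}-6-methoxy-4H-pyran-4-one
Product: 27 6-{2,4-dimethoxy-6-[(6-methoxy-4-oxo-4H-pyran-2-yl)methyl]benzoyl}-2,7-dimethoxy-5-methylnaphthalene-1,4-dione
Conditions: (NH4)2Ce(NO3)6 (2.5 equiv), MeCN–H2O (3:1), 0 °C
Reagents that add atoms: water, O
Why: oxidative demethylation by two equivalents of tetravalent cerium occurs at the only ring with a para-dimethoxy pair (the 5,6,8-trimethoxy ring B) via its radical cation and capture of water, whereas ring A, the acyl-deactivated meta-dimethoxy ring C and the methoxypyranone are much harder to oxidise, and any ortho-quinone isomer would converge on the same hydroxyquinone after step 14.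

Step 14
Reactants: 27 6-{2,4-dimethoxy-6-[(6-methoxy-4-oxo-4H-pyran-2-yl)methyl]benzoyl}-2,7-dimethoxy-5-methylnaphthalene-1,4-dione
Product: 28 6-{2,4-dihydroxy-6-[(4-hydroxy-2-oxo-2H-pyran-6-yl)methyl]benzoyl}-2,7-dihydroxy-5-methylnaphthalene-1,4-dione (CNP0141484.0)
Conditions: BBr3 (10 equiv), CH2Cl2, −78 → 25 °C; then H2O
Reagents that add atoms: none
Why: Lewis-acid ether cleavage, in which BBr3 removes the three aryl methyl groups (those ortho to the ketone helped by chelation) and bromide attacks the O-methyl groups of the two boron-complexed vinylogous esters, so that the freed 2-hydroxy-4-pyranone tautomerises to the 4-hydroxy-2-pyrone of ring D.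

**Compound list**

1 | 3-bromo-4,5-dimethoxybenzaldehyde | O=Cc1cc(Br)c(OC)c(OC)c1 | starting material
2 | 3-bromo-4,5-dimethoxyphenyl formate | O=COc1cc(Br)c(OC)c(OC)c1 | intermediate
3 | 3-bromo-4,5-dimethoxyphenol | Oc1cc(Br)c(OC)c(OC)c1 | intermediate
4 | 1-bromo-2,3,5-trimethoxybenzene | COc1cc(Br)c(OC)c(OC)c1 | intermediate
5 | 2-bromo-1-(morpholin-4-yl)ethan-1-one | BrCC(=O)N1CCOCC1 | starting material
6 | bromo[2-(morpholin-4-yl)-2-oxoethyl]zinc | Br[Zn]CC(=O)N1CCOCC1 | intermediate
7 | 1-(morpholin-4-yl)-2-(2,3,5-trimethoxyphenyl)ethan-1-one | O=C(Cc1cc(OC)cc(OC)c1OC)N1CCOCC1 | intermediate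
8 | prop-1-yn-1-ylmagnesium bromide | CC#C[Mg]Br | starting material
9 | bromomagnesium 2-(morpholin-4-yl)-1-(2,3,5-trimethoxyphenyl)pent-3-yn-2-olate | CC#CC(O[Mg]Br)(Cc1cc(OC)cc(OC)c1OC)N1CCOCC1 | intermediate
10 | 1-(2,3,5-trimethoxyphenyl)pent-3-yn-2-one | CC#CC(=O)Cc1cc(OC)cc(OC)c1OC | intermediate
11 | 3-iodo-5,7,8-trimethoxy-4-methylnaphthalen-2-ol | Cc1c(I)c(O)cc2c(OC)c(OC)cc(OC)c12 | intermediate
12 | 2-iodo-3,5,6,8-tetramethoxy-1-methylnaphthalene | Cc1c(I)c(OC)cc2c(OC)c(OC)cc(OC)c12 | intermediate
13 | 1-bromo-3,5-dimethoxybenzene | COc1cc(Br)cc(OC)c1 | starting material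
14 | [(2-bromo-4,6-dimethoxyphenyl)methylidene]dimethylazanium chloride | C[N+](C)=Cc1c(Br)cc(OC)cc1OC.[Cl-] | intermediate
15 | 2-bromo-4,6-dimethoxybenzaldehyde | O=Cc1c(Br)cc(OC)cc1OC | intermediate
16 | (3,5,6,8-tetramethoxy-1-methylnaphthalen-2-yl)lithium | Cc1c([Li])c(OC)cc2c(OC)c(OC)cc(OC)c12 | intermediate
17 | (2-bromo-4,6-dimethoxyphenyl)(3,5,6,8-tetramethoxy-1-methylnaphthalen-2-yl)methanol (racemic) | Cc1c(C(O)c3c(OC)cc(OC)cc3Br)c(OC)cc2c(OC)c(OC)cc(OC)c12 | intermediate
18 | (2-bromo-4,6-dimethoxyphenyl)(3,5,6,8-tetramethoxy-1-methylnaphthalen-2-yl)methanone | Cc1c(C(=O)c3c(OC)cc(OC)cc3Br)c(OC)cc2c(OC)c(OC)cc(OC)c12 | intermediate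
19 | 2,2,6-trimethyl-4H-1,3-dioxin-4-one | CC1=CC(=O)OC(C)(C)O1 | starting material
20 | lithium 2,2-dimethyl-6-methylidene-6H-1,3-dioxin-4-olate | C=C1C=C(O[Li])OC(C)(C)O1 | intermediate
21 | [(2,2-dimethyl-6-methylidene-6H-1,3-dioxin-4-yl)oxy]trimethylsilane | C=C1C=C(O[Si](C)(C)C)OC(C)(C)O1 | intermediate
22 | 6-{[3,5-dimethoxy-2-(3,5,6,8-tetramethoxy-1-methylnaphthalene-2-carbonyl)phenyl]methyl}-2,2-dimethyl-4H-1,3-dioxin-4-one | Cc1c(C(=O)c3c(OC)cc(OC)cc3CC4=CC(=O)OC(C)(C)O4)c(OC)cc2c(OC)c(OC)cc(OC)c12 | intermediate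
23 | 1,1-dimethoxyethene | C=C(OC)OC | starting material
24 | 5-[3,5-dimethoxy-2-(3,5,6,8-tetramethoxy-1-methylnaphthalene-2-carbonyl)phenyl]pent-1-ene-1,4-dione | Cc1c(C(=O)c3c(OC)cc(OC)cc3CC(=O)C=C=O)c(OC)cc2c(OC)c(OC)cc(OC)c12 | intermediate
25 | 6-{[3,5-dimethoxy-2-(3,5,6,8-tetramethoxy-1-methylnaphthalene-2-carbonyl)phenyl]methyl}-2,2-dimethoxy-2,3-dihydro-4H-pyran-4-one | Cc1c(C(=O)c3c(OC)cc(OC)cc3CC4=CC(=O)CC(OC)(OC)O4)c(OC)cc2c(OC)c(OC)cc(OC)c12 | intermediate
26 | 2-{[3,5-dimethoxy-2-(3,5,6,8-tetramethoxy-1-methylnaphthalene-2-carbonyl)phenyl]methyl}-6-methoxy-4H-pyran-4-one | Cc1c(C(=O)c3c(OC)cc(OC)cc3CC4=CC(=O)C=C(OC)O4)c(OC)cc2c(OC)c(OC)cc(OC)c12 | intermediate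
27 | 6-{2,4-dimethoxy-6-[(6-methoxy-4-oxo-4H-pyran-2-yl)methyl]benzoyl}-2,7-dimethoxy-5-methylnaphthalene-1,4-dione | Cc1c(C(=O)c3c(OC)cc(OC)cc3CC4=CC(=O)C=C(OC)O4)c(OC)cc2c1C(=O)C=C(OC)C2=O | intermediate
28 | 6-{2,4-dihydroxy-6-[(4-hydroxy-2-oxo-2H-pyran-6-yl)methyl]benzoyl}-2,7-dihydroxy-5-methylnaphthalene-1,4-dione | Cc1c(C(=O)c2c(O)cc(O)cc2Cc2cc(O)cc(=O)o2)c(O)cc2c1C(=O)C=C(O)C2=O | target

**Step count and risks**

Total steps: 14. Longest linear sequence: 12 steps (steps 1–6, 8, 9, 11–14).

Steps most likely to fail: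

1. Step 12. The acylketene may be consumed by ring closure onto ring C (C-acylation or electrocyclisation of its dienol form) or by dimerisation before the acetal captures it. The fallback avoids the acylketene and brings ring D in preformed; it sets out from 18 and returns to the route at 28. Ketone 18 would be borylated with bis(pinacolato)diboron, Pd(dppf)Cl2 and KOAc in dioxane to [3,5-dimethoxy-2-(3,5,6,8-tetramethoxy-1-methylnaphthalene-2-carbonyl)phenyl]boronic acid pinacol ester F1. Commercial 4-methoxy-6-methyl-2H-pyran-2-one would be brominated at the methyl group with N-bromosuccinimide under radical initiation to 6-(bromomethyl)-4-methoxy-2H-pyran-2-one F2. Suzuki–Miyaura coupling of the two (Pd(PPh3)4, K2CO3, THF–H2O) should give 6-{[3,5-dimethoxy-2-(3,5,6,8-tetramethoxy-1-methylnaphthalene-2-carbonyl)phenyl]methyl}-4-methoxy-2H-pyran-2-one F3. Oxidation with (NH4)2Ce(NO3)6 as in step 13 would give 6-{2,4-dimethoxy-6-[(4-methoxy-2-oxo-2H-pyran-6-yl)methyl]benzoyl}-2,7-dimethoxy-5-methylnaphthalene-1,4-dione F4, and BBr3 as in step 14 would then give 28.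

2. Step 11. Transmetalation of the silyl dienolate at the crowded arylpalladium centre may be slow, or coupling may occur at the α-carbon or be lost to protodesilylation. The fallback builds the dioxinone from an arylacetic acid; it sets out from 18 and returns at 22. Ketone 18 would be coupled with commercial (2-tert-butoxy-2-oxoethyl)zinc bromide (BrZnCH2CO2tBu; Pd(dba)2, P(tBu)3, THF), an enolate with no α/γ ambiguity, to give tert-butyl 2-[3,5-dimethoxy-2-(3,5,6,8-tetramethoxy-1-methylnaphthalene-2-carbonyl)phenyl]acetate F5. Cleavage with CF3CO2H in CH2Cl2 would give 2-[3,5-dimethoxy-2-(3,5,6,8-tetramethoxy-1-methylnaphthalene-2-carbonyl)phenyl]acetic acid F6. Condensation with 2,2-dimethyl-1,3-dioxane-4,6-dione (carbodiimide, 4-(dimethylamino)pyridine) would give 5-{2-[3,5-dimethoxy-2-(3,5,6,8-tetramethoxy-1-methylnaphthalene-2-carbonyl)phenyl]-1-hydroxyethylidene}-2,2-dimethyl-1,3-dioxane-4,6-dione F7. Heating F7 in toluene–acetone at about 90 °C should give 22 by loss of CO2 and capture of the acylketene by acetone.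

3. Step 14. Ether cleavage may be incomplete, or the methoxyquinone may decompose under the Lewis acid. The fallback reverses the order of deprotection and oxidation; it sets out from 26 and returns at 28. BBr3 would be applied to 26 at the arene oxidation level to give 6-{[3,5-dihydroxy-2-(3,5,6,8-tetrahydroxy-1-methylnaphthalene-2-carbonyl)phenyl]methyl}-4-hydroxy-2H-pyran-2-one F8. The 1,2,4-trihydroxylated ring B of F8 should then autoxidise with O2 in aqueous NaHCO3–MeOH to the hydroxyquinone 28.

**Further compounds**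

F1 | step 12 | [3,5-dimethoxy-2-(3,5,6,8-tetramethoxy-1-methylnaphthalene-2-carbonyl)phenyl]boronic acid pinacol ester | Cc1c(C(=O)c3c(OC)cc(OC)cc3B4OC(C)(C)C(C)(C)O4)c(OC)cc2c(OC)c(OC)cc(OC)c12
F2 | step 12 | 6-(bromomethyl)-4-methoxy-2H-pyran-2-one | COc1cc(CBr)oc(=O)c1
F3 | step 12 | 6-{[3,5-dimethoxy-2-(3,5,6,8-tetramethoxy-1-methylnaphthalene-2-carbonyl)phenyl]methyl}-4-methoxy-2H-pyran-2-one | Cc1c(C(=O)c3c(OC)cc(OC)cc3Cc4cc(OC)cc(=O)o4)c(OC)cc2c(OC)c(OC)cc(OC)c12
F4 | step 12 | 6-{2,4-dimethoxy-6-[(4-methoxy-2-oxo-2H-pyran-6-yl)methyl]benzoyl}-2,7-dimethoxy-5-methylnaphthalene-1,4-dione | Cc1c(C(=O)c3c(OC)cc(OC)cc3Cc4cc(OC)cc(=O)o4)c(OC)cc2c1C(=O)C=C(OC)C2=O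
F5 | step 11 | tert-butyl 2-[3,5-dimethoxy-2-(3,5,6,8-tetramethoxy-1-methylnaphthalene-2-carbonyl)phenyl]acetate | Cc1c(C(=O)c3c(OC)cc(OC)cc3CC(=O)OC(C)(C)C)c(OC)cc2c(OC)c(OC)cc(OC)c12
F6 | step 11 | 2-[3,5-dimethoxy-2-(3,5,6,8-tetramethoxy-1-methylnaphthalene-2-carbonyl)phenyl]acetic acid | Cc1c(C(=O)c3c(OC)cc(OC)cc3CC(=O)O)c(OC)cc2c(OC)c(OC)cc(OC)c12
F7 | step 11 | 5-{2-[3,5-dimethoxy-2-(3,5,6,8-tetramethoxy-1-methylnaphthalene-2-carbonyl)phenyl]-1-hydroxyethylidene}-2,2-dimethyl-1,3-dioxane-4,6-dione | Cc1c(C(=O)c3c(OC)cc(OC)cc3CC(O)=C4C(=O)OC(C)(C)OC4=O)c(OC)cc2c(OC)c(OC)cc(OC)c12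
F8 | step 14 | 6-{[3,5-dihydroxy-2-(3,5,6,8-tetrahydroxy-1-methylnaphthalene-2-carbonyl)phenyl]methyl}-4-hydroxy-2H-pyran-2-one | Cc1c(C(=O)c3c(O)cc(O)cc3Cc4cc(O)cc(=O)o4)c(O)cc2c(O)c(O)cc(O)c12
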